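## Structural features

- The target is a bis-ester. Its core is a cyclobutane-1,3-dicarboxylic acid with 4-hydroxy-3-methoxyphenyl groups on C2 and C4 in the centrosymmetric 1α,2α,3β,4β pattern (each aryl cis to one ester neighbour, trans to the other). Both carboxyls are esterified with the same enantiomer of a bicyclic amino alcohol.
- Each amino alcohol is a cis-fused octahydrocyclopenta[c]pyridine: ring A is the cyclopentane C4a, C5, C6, C7, C7a; ring B is the N-methylpiperidine C1, N2, C3, C4, C4a, C7a. It has five contiguous stereocentres, C4 (R), C4a (S), C7a (R), C7 (S), C6 (R).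
- H4, H4a and H7a lie on one face. The C4 methyl sits on the concave side of the folded bicycle; the C7 methyl and the C6 oxygen sit on the convex side, cis to each other.
- Fragile groups are the free phenols, the two basic tertiary amines, and the esters of a hindered secondary alcohol on an aryl-substituted cyclobutane whose four ring carbons are all benzylic or α to an ester. The esters therefore belong at the end of the route.
- The cyclobutane is an achiral head-to-tail dimer of a ferulic-type cinnamic acid. The real difficulty is the amine unit: five stereocentres, the concave C4 methyl, and a nitrogen in a ring that offers no other heteroatom handle.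
- The feature exploited: if C1 is bonded to C3 in place of N2, the carbons C1, C3, C4, C4a, C7a form a cyclopentenone fused to ring A. This bicyclo[3.3.0]octenone comes in one (2+2+1) step from an acyclic enyne, and its folded shape lets C4 and C4a be set from the convex face before C1–C3 is cut and N2 inserted.

## Logic of the disconnections

**26 to 25.** The two aryl O–CH2Ph bonds are cut. Free phenols would compete as nucleophiles in the esterification, so they are masked until the end. No skeletal simplification results. The forward step must remove benzyl groups without touching the esters, the amines or the four-membered ring.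

**25 to 23 and two molecules of 18.** The two C6–O bonds are cut on the alkyl side, not the acyl side. Forming them with inversion means the alcohol can carry its oxygen on the concave face, which is what the earlier steps deliver most easily. The molecule splits into an achiral diacid and two identical C11 amino alcohols. The forward step must be a clean double SN2 displacement at a hindered secondary carbon.

**23 to two molecules of 22.** The two ring bonds that join the α-carbon of one cinnamic acid to the β-carbon of the other are cut. The ring and its four stereocentres then come from one achiral monomer. The forward step must pair the alkenes head-to-tail across an inversion centre.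

**22 to 19 and 20.** The aryl O–benzyl bond is cut, leading back to a commercial hydroxycinnamic acid. The forward step must leave the acid free.

**18 to 16 (through 17).** The C3 methylene is traced to a lactam carbonyl and the C6 hydroxyl to a silyl ether. The lactam marks where the nitrogen was acylated on ring closure. The forward step is a hydride reduction and an ether cleavage that touch no stereocentre.

**16 to 13 and 14.** Both C–N bonds of ring B (N2–C1 and N2–C3) are cut. The nitrogen and its methyl group come from one simple amine, and what remains is a nitrogen-free cyclopentane with an aldehyde at C1 and an acid at C3. The forward step must not epimerise C7a, which is α to the aldehyde.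

**13 to 12 to 11.** C1 and C3 are reconnected. The aldehyde and acid are the two ends of a cleaved enol double bond of a cyclopentanone. This turns a cyclopentane with two stereodefined side chains into a rigid bicyclo[3.3.0]octanone. The forward step needs regioselective enolisation toward C1 and away from C4.

**11 to 10.** The C4–H and C4a–H bonds are removed to give the conjugated enone. The forward step must add both hydrogens from the convex face and leave C4 unepimerised.

**10 to 8.** C4a–C7a, C3–C4 and C1–C3 are cut, with C3 returned to carbon monoxide. Both rings open to an acyclic 1,6-enyne with two stereocentres. The forward step must select one face of the alkene under the influence of C7.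

**8 to 6 and 7; 6 to 2 and 3; 2 to 1.** The O–Si bond is cut, then the C6–C7 bond between the carbinol and the methyl-bearing allylic carbon, then the aldehyde is traced to the alcohol. Both acyclic stereocentres arise in one reagent-controlled C–C bond formation, from a C5 alkynol and a C4 alkene. The forward steps must handle a labile β,γ-alkynyl aldehyde and keep the Z geometry of the crotyl reagent.

## Other disconnections considered

**Alternative 1:** pyrrolidine ring contraction.
- Cut: one cyclobutane bond between an aryl-bearing and an ester-bearing carbon, with nitrogen put back between them. This leads to the pyrrolidine A2.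
- Forward key step: the secondary amine of A2 would be N-aminated by an iodonitrene (hypervalent iodine oxidant plus an ammonia source). The 1,1-diazene loses N2 and the 1,4-biradical should collapse faster than it rotates, giving the cyclobutane diester A1 with retention at both carbons.
- In favour: solution chemistry independent of crystal packing; head-to-tail regiochemistry is fixed by the (3+2) cycloaddition that would build A2; racemic A2 suffices because A1 is achiral.
- Against: A2 needs the 2,5-trans arrangement, which a standard endo azomethine ylide cycloaddition does not deliver, so an epimerisation or an exo-selective variant is needed. The benzylic 1,4-biradical can fragment to two alkenes. A1 carries methyl esters and aryl acetates, so hydrolysis (which also strips the acetates) and re-protection are required before it can replace 23.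
- Comparison: it addresses only the achiral four-membered ring (four of fourteen stereocentres) and leaves the amine unit untouched, whereas the chosen key step builds the carbon framework of that unit. Mechanistically it is a radical-pair recombination against a metal-templated cycloaddition; both are stereospecific in principle. On independence from crystal packing it is better than step 11 of the chosen plan. On step count it is poorer (about six operations to a usable diacid against two).

**Alternative 2:** electroreductive decarboxylative radical cyclisation.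
- Cut: C1–C7a of ring B. This gives the redox-active ester A4, in which nitrogen, its methyl, C3, C4 and C4a are in place and ring A is a 2-methylcyclopentenone.
- Forward key step: cathodic reduction of the N-hydroxyphthalimide ester would release CO2 and a nucleophilic α-amino radical at C1. This should add 6-exo to the enone β-carbon C7a; reduction and protonation of the α-keto radical would give the amino ketone A3.
- In favour: nitrogen is carried through, so no temporary C–C bond, ozonolysis or lactam reduction is needed. The tether forces the cis ring fusion. The polarity match is good. A3 could be reduced from the convex face to 18 and joined as in steps 12 and 13.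
- Against: C4 and C4a must be set beforehand in a 4-substituted cyclopentenone with an adjacent side-chain stereocentre, for which nothing as simple as a crotylation is at hand. C7 is set only by protonation α to the ketone and would rely on equilibration to the exo methyl. A β-amino ketone can open by retro-Michael reaction. Tertiary amines are oxidisable at the counter electrode unless a divided cell or sacrificial anode is used.
- Comparison: both plans close a ring onto a cyclopentene π-bond, but the alternative closes ring B onto a preformed ring A, while the chosen plan forms ring A and a carbocyclic stand-in for ring B together. One is a one-electron conjugate addition, the other a two-electron organocobalt insertion. After the key step the alternative is better (two steps to 18 instead of five). It is equal in delivering the C6-epimeric alcohol needed for the inverting esterification. Before the key step the chosen plan is shorter and better controlled (three steps, both acyclic centres by reagent control).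

**Alternative 3:** coumarin photodimer.
- Cut: the same pair of cyclobutane bonds as in step 11, but made in the coumarin A6, where the lactone holds the cinnamate in its Z form.
- Forward key step: irradiation of crystalline A6 packed in centrosymmetric pairs would give the anti head-to-tail dimer A5, a bis-dihydrocoumarin whose four ring carbons have the relative configuration of 23.
- In favour: coumarins absorb at longer wavelength and cannot waste light on E/Z isomerisation. The cis lactone fusions of A5 translate into the required aryl/carboxyl relationships. The aryl ester of A5 is an activated acyl group.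
- Against: which of the four possible coumarin dimers forms is again decided by the crystal. Each aryl ring of A5 carries an extra oxygen ortho to the cyclobutane that must be removed after lactone opening (two sulfonylation–reduction sequences). The freed phenol tends to re-close the lactone. Direct acylation of an alcohol by A5 would go with retention and would need the C6 epimer of 18.
- Comparison: on topochemical risk it is equal to step 11. On photochemical efficiency it is better. On step economy it is clearly poorer (four or more extra operations), and like alternative 1 it addresses only the achiral core.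

Key step: step 4

**Assumption (remark on the chemistry):** both amino alcohol units are (4R,4aS,6R,7S,7aR) and the diacid core is the achiral centrosymmetric isomer, so a single bis-ester results whichever carboxyl reacts first.

**Numbering:** the atom labels C1, N2, C3, C4, C4a, C5, C6, C7, C7a of the final bicyclic amine are used throughout, including for acyclic and carbocyclic precursors.

**Configuration check:** 8 is the syn (3S,4S) isomer. Its C4 becomes C6 with the oxygen on the concave face (the epimer of the target at this centre, corrected by the inverting esterification in step 12); its C3 becomes C7. The enone 10 has only one sp3 ring-fusion carbon, so the cis ring fusion is created in step 5, not step 4. The tert-butyldimethylsilyl group is kept because its bulk on the concave face supports step 5 while sitting one carbon away from the alkene in step 4.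

## Route

Step 1
Reactants: 1 pent-3-yn-1-ol
Product: 2 pent-3-ynal
Conditions: Dess–Martin periodinane (1.2 equiv), CH2Cl2, 0 °C → rt; cold aqueous NaHCO3/Na2S2O3 wash; dried solution concentrated cold and used at once
Reagents that add atoms: none
Why: Dess–Martin oxidation of a primary alcohol stops at the aldehyde under amine-free conditions, which matters because this β,γ-alkynyl aldehyde isomerises to the conjugated allenal with base; the volatile product is kept cold in solution and carried straight on.

Step 2
Reactants: 2 pent-3-ynal; 3 (Z)-but-2-ene
Product: 6 (3S,4S)-3-methyloct-1-en-6-yn-4-ol, via (Z)-crotyldiisopinocampheylborane 4 (not isolated), via diisopinocampheylborinate ester 5 (not isolated)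
Conditions: 3 (excess), KOtBu, n-BuLi, THF, −78 → −45 °C; (+)-Ipc2BOMe [from (−)-α-pinene], −78 °C; BF3·OEt2; 2, −78 °C; then NaOH, H2O2, 0 °C → rt
Reagents that add atoms: (Z)-but-2-ene 3, C/C=C\C
Why: Asymmetric (Z)-crotylboration through a closed chair transition state, so the Z geometry of the crotylborane (from (Z)-crotylpotassium, C4H7K, kept at or below −45 °C) becomes the syn relationship of the methyl and hydroxyl groups. The isopinocampheyl groups of this antipode should direct attack to the Re face of the aldehyde, setting C6 (S) and C7 (S) by reagent control; the opposite reagent would give the enantiomer. Alkaline peroxide cleaves the borinate without touching alkyne or alkene.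

Step 3
Reactants: 6 (3S,4S)-3-methyloct-1-en-6-yn-4-ol; 7 tert-butyldimethylsilyl chloride
Product: 8 tert-butyldimethyl{[(3S,4S)-3-methyloct-1-en-6-yn-4-yl]oxy}silane
Conditions: imidazole, DMF, rt
Reagents that add atoms: tert-butyldimethylsilyl chloride 7, CC(C)(C)[Si](C)(C)Cl
Why: Standard imidazole-promoted silylation of a secondary alcohol; the ether survives cobalt carbonyl, amide base, ozone and hydride and later shields the concave face.

Step 4
Reactants: 8 tert-butyldimethyl{[(3S,4S)-3-methyloct-1-en-6-yn-4-yl]oxy}silane
Product: 10 (5S,6S,6aS)-5-[(tert-butyldimethylsilyl)oxy]-3,6-dimethyl-4,5,6,6a-tetrahydropentalen-2(1H)-one, via hexacarbonyldicobalt alkyne complex 9 (not isolated)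
Conditions: Co2(CO)8 (1.1 equiv), CH2Cl2, rt, 2 h; then N-methylmorpholine N-oxide (8 equiv), 0 °C → rt
Reagents that add atoms: Co2(CO)8 (octacarbonyldicobalt, supplies one CO), O=C=[Co](=C=O)(=C=O)(=C=O)[Co](=C=O)(=C=O)(=C=O)=C=O
Why: Intramolecular Pauson–Khand reaction of a 1,6-enyne bearing an allylic substituent is the closest known reaction type. Co2(CO)8 (zerovalent cobalt) first binds the alkyne as the hexacarbonyldicobalt complex 9; the N-oxide then oxidises one CO ligand to CO2 and frees a coordination site for the tethered alkene. Insertion of the alkene into the Co–C bond at the inner alkyne carbon forms C4a–C7a and closes ring A (C4a, C5, C6, C7, C7a) in an exo mode dictated by the three-atom tether, which also fixes the regiochemistry. Migratory insertion of CO at the C1–Co bond and reductive elimination then form C1–C3 and C3–C4 and close the cyclopentenone (C1, C3, C4, C4a, C7a) as the second ring, a formal (2+2+1) union of alkyne, alkene and CO. The only new stereocentre, C7a, is set in the alkene insertion: the C7 methyl takes the exo (pseudo-equatorial) position of the envelope-like transition state to avoid allylic strain with the terminal CH2 and the cobalt cluster, so H7a ends up cis to the C7 methyl. The C6 silyl ether, one carbon further from the alkene, is thereby placed on the concave face and should perturb this preference less than the adjacent methyl enforces it. The selectivity needed is this diastereofacial choice of the alkene; it is secured by the C7 stereocentre and helped by running the N-oxide-promoted variant at or below room temperature under kinetic control. The methyl-capped alkyne puts the methyl on C4 and avoids the side reactions of terminal alkyne complexes.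

Step 5
Reactants: 10 (5S,6S,6aS)-5-[(tert-butyldimethylsilyl)oxy]-3,6-dimethyl-4,5,6,6a-tetrahydropentalen-2(1H)-one
Product: 11 (3R,3aR,5S,6S,6aR)-5-[(tert-butyldimethylsilyl)oxy]-3,6-dimethylhexahydropentalen-2(1H)-one
Conditions: H2 (1–4 atm), Pd/C (palladium on carbon), EtOAc, rt
Reagents that add atoms: none
Why: Heterogeneous hydrogenation of the conjugated tetrasubstituted alkene should deliver both hydrogens from the convex face (the face of H7a), because ring A and the concave silyl ether block the other side. This sets C4a (cis fusion) and C4 (methyl on the concave face); neutral solvent and short contact time avoid epimerisation of C4, which is α to the ketone.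

Step 6
Reactants: 11 (3R,3aR,5S,6S,6aR)-5-[(tert-butyldimethylsilyl)oxy]-3,6-dimethylhexahydropentalen-2(1H)-one
Product: 12 (1R,3aR,4S,5S,6aR)-5-[(tert-butyldimethylsilyl)oxy]-1,4-dimethyl-2-[(trimethylsilyl)oxy]-1,3a,4,5,6,6a-hexahydropentalene
Conditions: LiN(iPr)2 (commercial solution), Me3SiCl present from the start, THF, −78 °C; cold NaHCO3 work-up, used crude
Reagents that add atoms: chlorotrimethylsilane, C[Si](C)(C)Cl
Why: Kinetic deprotonation by the hindered amide base occurs at the methylene C1 and not at the methine C4; internal silyl quench traps the enolate before it can equilibrate, so the enol double bond lies between C3 and C1 and C4 stays untouched.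

Step 7
Reactants: 12 (1R,3aR,4S,5S,6aR)-5-[(tert-butyldimethylsilyl)oxy]-1,4-dimethyl-2-[(trimethylsilyl)oxy]-1,3a,4,5,6,6a-hexahydropentalene
Product: 13 (2R)-2-[(1R,2R,3S,4S)-4-[(tert-butyldimethylsilyl)oxy]-2-formyl-3-methylcyclopentyl]propanoic acid
Conditions: O3, CH2Cl2/MeOH, −78 °C; then Me2S, −78 °C → rt
Reagents that add atoms: ozone, [O-][O+]=O
Why: Ozonolysis of a silyl enol ether cleaves the only C=C bond in the molecule, the temporary C1–C3 link; reductive work-up leaves C1 as the aldehyde and C3 as the carboxylic acid, and the cold neutral conditions do not enolise C4 or C7a.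

Step 8
Reactants: 13 (2R)-2-[(1R,2R,3S,4S)-4-[(tert-butyldimethylsilyl)oxy]-2-formyl-3-methylcyclopentyl]propanoic acid; 14 methylamine
Product: 16 (4R,4aR,6S,7S,7aR)-6-[(tert-butyldimethylsilyl)oxy]-2,4,7-trimethyloctahydro-3H-cyclopenta[c]pyridin-3-one, via N-methyl amino acid 15 (not isolated)
Conditions: MeNH2 (2 M in MeOH, excess), H2 (1 atm), Pd/C, MeOH, rt; filter, concentrate; then toluene, 110 °C (Dean–Stark)
Reagents that add atoms: methylamine 14, CN
Why: Reductive amination by hydrogenation of the N-methyl imine forms N2–C1, with excess amine suppressing double alkylation. The volatile amine leaves on evaporation and the zwitterionic δ-amino acid, held cis on the cyclopentane, should close the six-membered lactam (N2–C3) on heating with loss of water. Prompt reduction of the imine limits epimerisation at C7a.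

Step 9
Reactants: 16 (4R,4aR,6S,7S,7aR)-6-[(tert-butyldimethylsilyl)oxy]-2,4,7-trimethyloctahydro-3H-cyclopenta[c]pyridin-3-one
Product: 18 (4R,4aS,6S,7S,7aR)-2,4,7-trimethyloctahydro-1H-cyclopenta[c]pyridin-6-ol, via silyl-protected amine 17 (not isolated)
Conditions: LiAlH4, THF, 0 → 65 °C; then MeOH, 3 M aqueous HCl, rt; NaOH to pH 12, extraction
Reagents that add atoms: none
Why: LiAlH4 reduces the tertiary lactam to the N-methylpiperidine; the acidic quench cleaves the silyl ether and dissolves the aluminium salts, and basification releases the amino alcohol. No stereocentre is involved.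

Step 10
Reactants: 19 ferulic acid, (E)-3-(4-hydroxy-3-methoxyphenyl)prop-2-enoic acid; 20 benzyl bromide
Product: 22 (E)-3-[4-(benzyloxy)-3-methoxyphenyl]prop-2-enoic acid, via benzyl ester benzyl ether 21 (not isolated)
Conditions: BnBr (2.3 equiv), K2CO3, DMF, 60 °C; then 2 M NaOH, MeOH, 60 °C; HCl to pH 2
Reagents that add atoms: benzyl bromide 20, BrCc1ccccc1
Why: Williamson alkylation of phenoxide and carboxylate followed by saponification of the benzyl ester only; the aryl benzyl ether is stable to hydroxide and the E alkene is unaffected.

Step 11
Reactants: 22 (E)-3-[4-(benzyloxy)-3-methoxyphenyl]prop-2-enoic acid (two molecules)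
Product: 23 (1α,2α,3β,4β)-2,4-bis[4-(benzyloxy)-3-methoxyphenyl]cyclobutane-1,3-dicarboxylic acid
Conditions: hν (high-pressure mercury lamp, Pyrex, λ > 300 nm), finely ground crystals stirred as a suspension in water, rt
Reagents that add atoms: none
Why: Topochemical [2+2] photodimerisation in the crystal. Cinnamic acids that pack as hydrogen-bonded dimers stacked antiparallel across an inversion centre, with the alkenes within about 4 Å, give the head-to-tail centrosymmetric dimer, with the trans geometry of each alkene kept and the new bonds cis. The solid state suppresses the E/Z isomerisation and isomer mixtures of solution photochemistry.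

Step 12
Reactants: 23 (1α,2α,3β,4β)-2,4-bis[4-(benzyloxy)-3-methoxyphenyl]cyclobutane-1,3-dicarboxylic acid; 18 (4R,4aS,6S,7S,7aR)-2,4,7-trimethyloctahydro-1H-cyclopenta[c]pyridin-6-ol (2.4 equiv)
Product: 25 bis[(4R,4aS,6R,7S,7aR)-2,4,7-trimethyloctahydro-1H-cyclopenta[c]pyridin-6-yl] (1α,2α,3β,4β)-2,4-bis[4-(benzyloxy)-3-methoxyphenyl]cyclobutane-1,3-dicarboxylate, via mono-ester mono-acid 24 (not isolated)
Conditions: PPh3, diisopropyl azodicarboxylate (DIAD), THF, 0 °C → rt
Reagents that add atoms: none
Why: Double Mitsunobu esterification: the alkoxyphosphonium ion of the concave-face C6 alcohol is displaced by carboxylate from the open convex face with inversion, converting C6 (S) into the (R) ester of the target. The two enantiotopic carboxyls react with the same enantiomer of 18, so both possible mono-esters converge on one bis-ester, and the benzyl ethers prevent alkylation of the phenols.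

Step 13
Reactants: 25 bis[(4R,4aS,6R,7S,7aR)-2,4,7-trimethyloctahydro-1H-cyclopenta[c]pyridin-6-yl] (1α,2α,3β,4β)-2,4-bis[4-(benzyloxy)-3-methoxyphenyl]cyclobutane-1,3-dicarboxylate
Product: 26 bis[(4R,4aS,6R,7S,7aR)-2,4,7-trimethyloctahydro-1H-cyclopenta[c]pyridin-6-yl] (1α,2α,3β,4β)-2,4-bis(4-hydroxy-3-methoxyphenyl)cyclobutane-1,3-dicarboxylate (CNP0283097.2)
Conditions: H2 (1 atm), Pd/C, MeOH/EtOAc, rt
Reagents that add atoms: none
Why: Hydrogenolysis of aryl benzyl ethers over palladium under neutral conditions; alkyl esters, tertiary amines and the cyclobutane are inert, so the fragile phenols appear only in the last step.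

## Compound list

1 | pent-3-yn-1-ol | CC#CCCO | starting material
2 | pent-3-ynal | CC#CCC=O | intermediate
3 | (Z)-but-2-ene | C/C=C\C | starting material
4 | [(2Z)-but-2-en-1-yl]bis[(1S,2R,3S,5S)-2,6,6-trimethylbicyclo[3.1.1]heptan-3-yl]borane | C/C=C\CB([C@H]1C[C@H]2C[C@@H]([C@@H]1C)C2(C)C)[C@H]1C[C@H]2C[C@@H]([C@@H]1C)C2(C)C | intermediate (not isolated)
5 | (3S,4S)-3-methyloct-1-en-6-yn-4-yl bis[(1S,2R,3S,5S)-2,6,6-trimethylbicyclo[3.1.1]heptan-3-yl]borinate | O(B([C@H]1C[C@H]2C[C@@H]([C@@H]1C)C2(C)C)[C@H]1C[C@H]2C[C@@H]([C@@H]1C)C2(C)C)[C@H]([C@@H](C)C=C)CC#CC | intermediate (not isolated)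
6 | (3S,4S)-3-methyloct-1-en-6-yn-4-ol (syn) | O[C@H]([C@@H](C)C=C)CC#CC | intermediate
7 | tert-butyldimethylsilyl chloride | CC(C)(C)[Si](C)(C)Cl | starting material
8 | tert-butyldimethyl{[(3S,4S)-3-methyloct-1-en-6-yn-4-yl]oxy}silane | CC(C)(C)[Si](C)(C)O[C@H]([C@@H](C)C=C)CC#CC | intermediate
9 | hexacarbonyldicobalt complex of the alkyne of 8 (C2Co2 tetrahedrane with a Co–Co bond) | CC(C)(C)[Si](C)(C)O[C@H]([C@@H](C)C=C)CC12C3(C)[Co]1(=C=O)(=C=O)(=C=O)[Co]23(=C=O)(=C=O)=C=O | intermediate (not isolated)
10 | (5S,6S,6aS)-5-[(tert-butyldimethylsilyl)oxy]-3,6-dimethyl-4,5,6,6a-tetrahydropentalen-2(1H)-one | CC(C)(C)[Si](C)(C)O[C@H]1CC2=C(C)C(=O)C[C@H]2[C@@H]1C | intermediate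
11 | (3R,3aR,5S,6S,6aR)-5-[(tert-butyldimethylsilyl)oxy]-3,6-dimethylhexahydropentalen-2(1H)-one (cis-fused) | CC(C)(C)[Si](C)(C)O[C@H]1C[C@H]2[C@@H](C)C(=O)C[C@H]2[C@@H]1C | intermediate
12 | (1R,3aR,4S,5S,6aR)-5-[(tert-butyldimethylsilyl)oxy]-1,4-dimethyl-2-[(trimethylsilyl)oxy]-1,3a,4,5,6,6a-hexahydropentalene | CC(C)(C)[Si](C)(C)O[C@H]1C[C@H]2[C@@H](C)C(O[Si](C)(C)C)=C[C@H]2[C@@H]1C | intermediate
13 | (2R)-2-[(1R,2R,3S,4S)-4-[(tert-butyldimethylsilyl)oxy]-2-formyl-3-methylcyclopentyl]propanoic acid | CC(C)(C)[Si](C)(C)O[C@H]1C[C@@H]([C@@H](C)C(=O)O)[C@@H](C=O)[C@@H]1C | intermediate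
14 | methylamine | CN | starting material
15 | (2R)-2-[(1R,2R,3S,4S)-4-[(tert-butyldimethylsilyl)oxy]-3-methyl-2-[(methylamino)methyl]cyclopentyl]propanoic acid | CC(C)(C)[Si](C)(C)O[C@H]1C[C@@H]([C@@H](C)C(=O)O)[C@@H](CNC)[C@@H]1C | intermediate (not isolated)
16 | (4R,4aR,6S,7S,7aR)-6-[(tert-butyldimethylsilyl)oxy]-2,4,7-trimethyloctahydro-3H-cyclopenta[c]pyridin-3-one | CC(C)(C)[Si](C)(C)O[C@H]1C[C@@H]2[C@@H](CN(C)C(=O)[C@@H]2C)[C@@H]1C | intermediate
17 | (4R,4aS,6S,7S,7aR)-6-[(tert-butyldimethylsilyl)oxy]-2,4,7-trimethyloctahydro-1H-cyclopenta[c]pyridine | CC(C)(C)[Si](C)(C)O[C@H]1C[C@@H]2[C@@H](CN(C)C[C@@H]2C)[C@@H]1C | intermediate (not isolated)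
18 | (4R,4aS,6S,7S,7aR)-2,4,7-trimethyloctahydro-1H-cyclopenta[c]pyridin-6-ol (C6 epimer of the amino alcohol in the target) | O[C@H]1C[C@@H]2[C@@H](CN(C)C[C@@H]2C)[C@@H]1C | intermediate
19 | ferulic acid, (E)-3-(4-hydroxy-3-methoxyphenyl)prop-2-enoic acid | COc1cc(/C=C/C(=O)O)ccc1O | starting material
20 | benzyl bromide | BrCc1ccccc1 | starting material
21 | benzyl (E)-3-[4-(benzyloxy)-3-methoxyphenyl]prop-2-enoate | COc1cc(/C=C/C(=O)OCc2ccccc2)ccc1OCc1ccccc1 | intermediate (not isolated)
22 | (E)-3-[4-(benzyloxy)-3-methoxyphenyl]prop-2-enoic acid | COc1cc(/C=C/C(=O)O)ccc1OCc1ccccc1 | intermediate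
23 | (1α,2α,3β,4β)-2,4-bis[4-(benzyloxy)-3-methoxyphenyl]cyclobutane-1,3-dicarboxylic acid (centrosymmetric, achiral) | COc1cc([C@H]2[C@H](C(=O)O)[C@H](c3ccc(OCc4ccccc4)c(OC)c3)[C@H]2C(=O)O)ccc1OCc1ccccc1 | intermediate
24 | mono-ester of 23 with the C6-inverted amino alcohol, (6R) ester, other carboxyl free (one of two mono-esters that converge) | COc1cc([C@H]2[C@H](C(=O)O[C@@H]3C[C@@H]4[C@@H](CN(C)C[C@@H]4C)[C@@H]3C)[C@H](c3ccc(OCc4ccccc4)c(OC)c3)[C@H]2C(=O)O)ccc1OCc1ccccc1 | intermediate (not isolated)
25 | bis[(4R,4aS,6R,7S,7aR)-2,4,7-trimethyloctahydro-1H-cyclopenta[c]pyridin-6-yl] (1α,2α,3β,4β)-2,4-bis[4-(benzyloxy)-3-methoxyphenyl]cyclobutane-1,3-dicarboxylate | COc1cc([C@H]2[C@H](C(=O)O[C@@H]3C[C@@H]4[C@@H](CN(C)C[C@@H]4C)[C@@H]3C)[C@H](c3ccc(OCc4ccccc4)c(OC)c3)[C@H]2C(=O)O[C@@H]2C[C@@H]3[C@@H](CN(C)C[C@@H]3C)[C@@H]2C)ccc1OCc1ccccc1 | intermediate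
26 | bis[(4R,4aS,6R,7S,7aR)-2,4,7-trimethyloctahydro-1H-cyclopenta[c]pyridin-6-yl] (1α,2α,3β,4β)-2,4-bis(4-hydroxy-3-methoxyphenyl)cyclobutane-1,3-dicarboxylate | COc1cc([C@H]2[C@H](C(=O)O[C@@H]3C[C@@H]4[C@@H](CN(C)C[C@@H]4C)[C@@H]3C)[C@H](c3ccc(O)c(OC)c3)[C@H]2C(=O)O[C@@H]2C[C@@H]3[C@@H](CN(C)C[C@@H]3C)[C@@H]2C)ccc1O | target

## Step count and least certain steps

Total step count: 13 (nine for the amino alcohol, two for the diacid, two after the junction). Longest linear sequence: 11 steps (steps 1 to 9, then 12 and 13).

**Step 4 (key step).**
- What may go wrong: insufficient facial discrimination in the alkene insertion, because the concave-face silyl ether works against the exo preference of the C7 methyl, so the C7a epimer forms alongside; or oxidative decomposition of the alkyne complex by the N-oxide before cyclisation.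
- Fallback, from 8 back to 10: zirconocene-mediated bicyclisation followed by carbonylation. Cp2ZrCl2 with two equivalents of n-BuLi in THF (−78 °C → rt) generates a divalent zirconium equivalent that couples alkyne and alkene to the zirconacyclopentene F1 (not isolated). Because this oxidative coupling is reversible, the diastereomer with the exo C7 methyl should accumulate under thermodynamic control. CO (1 atm, 0 °C) then inserts and reductive elimination releases 10.

**Step 2 (with step 1).**
- What may go wrong: isomerisation of the β,γ-alkynyl aldehyde to the allenal and evaporative loss before C–C bond formation; partial Z to E equilibration of the crotylpotassium on warming, eroding the syn selectivity.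
- Fallback, from 3 (converted into borane 4 as in step 2) back to 6, replacing the labile aldehyde by the stable commercial (tert-butyldimethylsilyloxy)acetaldehyde. The same crotylboration should give (2R,3S)-1-[(tert-butyldimethylsilyl)oxy]-3-methylpent-4-en-2-ol F2. Tetrabutylammonium fluoride in THF frees (2R,3S)-3-methylpent-4-ene-1,2-diol F3. NaH and N-tosylimidazole in THF sulfonylate the primary hydroxyl to (2R,3S)-2-hydroxy-3-methylpent-4-en-1-yl 4-methylbenzenesulfonate F4 (not isolated), whose alkoxide closes to (2R)-2-[(2S)-but-3-en-2-yl]oxirane F5 with retention at the carbinol carbon. Opening of F5 at its CH2 terminus by 1-propynyllithium (CH3C≡CLi) with BF3·OEt2 in THF at −78 °C gives 6.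

**Step 5.**
- What may go wrong: sluggish reduction of the tetrasubstituted alkene, hydrogen delivery to the concave face, or palladium-mediated epimerisation at C4 toward the more stable exo methyl.
- Fallback, from 10 back to 11: dissolving-metal reduction. Li in liquid NH3/THF with one equivalent of t-BuOH at −78 °C protonates C4a to the only strain-free, cis-fused ring junction and leaves the regiodefined lithium enolate F6 (not isolated). Inverse quench into cold aqueous NH4Cl should protonate C4 kinetically from the convex face, leaving the methyl on the concave side as in 11.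

**Step 11.**
- What may go wrong: a crystal form of 22 in which the alkenes are too far apart or stacked head-to-head, giving no reaction or the wrong dimer; E/Z isomerisation at crystal surfaces.
- Fallback, from 19 (and 18) back to 26, changing the group on the phenol to one that alters the packing and is carried to the end. TsCl in aqueous NaOH (Schotten–Baumann conditions) gives (E)-3-{3-methoxy-4-[(4-methylbenzenesulfonyl)oxy]phenyl}prop-2-enoic acid F7. Irradiation of its crystals as in step 11 should give the head-to-tail bis-sulfonate diacid F8. Double Mitsunobu coupling of F8 with 18 as in step 12 gives the bis-sulfonate diester F9. Mg in MeOH at 0 °C → rt cleaves the two aryl sulfonate S–O bonds by electron transfer, leaving the alkyl esters, and releases 26.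

**Step 12.**
- What may go wrong: elimination from the alkoxyphosphonium ion toward C5 or C7 instead of substitution, or stalling at mono-ester 24 because its remaining carboxylate is hindered and the ammonium carboxylate is poorly soluble.
- Fallback, from 18 back to 25, separating inversion from coupling. Mitsunobu reaction of 18 with 4-nitrobenzoic acid (PPh3, DIAD, THF), a small and acidic partner suited to hindered alcohols, gives the inverted ester (4R,4aS,6R,7S,7aR)-2,4,7-trimethyloctahydro-1H-cyclopenta[c]pyridin-6-yl 4-nitrobenzoate F10. K2CO3 in MeOH releases the (6R) amino alcohol (4R,4aS,6R,7S,7aR)-2,4,7-trimethyloctahydro-1H-cyclopenta[c]pyridin-6-ol F11. Separately, 23 with oxalyl chloride and catalytic DMF in CH2Cl2 gives the diacid dichloride F12. F12 acylates two equivalents of F11 with retention (Et3N, 4-dimethylaminopyridine, CH2Cl2, 0 °C → rt) to give 25.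

## Further compounds

F1 | step 4 | bis(cyclopentadienyl)zirconacyclopentene from 8 (Zr bonded to C4 and C1, C4a–C7a bond formed, C7 methyl exo) | CC(C)(C)[Si](C)(C)O[C@H]1CC2=C(C)[Zr](C3C=CC=C3)(C3C=CC=C3)C[C@H]2[C@@H]1C
F2 | step 2 | (2R,3S)-1-[(tert-butyldimethylsilyl)oxy]-3-methylpent-4-en-2-ol | O[C@H]([C@@H](C)C=C)CO[Si](C)(C)C(C)(C)C
F3 | step 2 | (2R,3S)-3-methylpent-4-ene-1,2-diol | O[C@H]([C@@H](C)C=C)CO
F4 | step 2 | (2R,3S)-2-hydroxy-3-methylpent-4-en-1-yl 4-methylbenzenesulfonate | O[C@H]([C@@H](C)C=C)COS(=O)(=O)c1ccc(C)cc1
F5 | step 2 | (2R)-2-[(2S)-but-3-en-2-yl]oxirane | C1O[C@@H]1[C@@H](C)C=C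
F6 | step 5 | lithium enolate (C3–C4 enolate) of cis-fused ketone 11 | [Li+].CC(C)(C)[Si](C)(C)O[C@H]1C[C@H]2C(C)=C([O-])C[C@H]2[C@@H]1C
F7 | step 11 | (E)-3-{3-methoxy-4-[(4-methylbenzenesulfonyl)oxy]phenyl}prop-2-enoic acid | COc1cc(/C=C/C(=O)O)ccc1OS(=O)(=O)c1ccc(C)cc1
F8 | step 11 | (1α,2α,3β,4β)-2,4-bis{3-methoxy-4-[(4-methylbenzenesulfonyl)oxy]phenyl}cyclobutane-1,3-dicarboxylic acid | COc1cc([C@H]2[C@H](C(=O)O)[C@H](c3ccc(OS(=O)(=O)c4ccc(C)cc4)c(OC)c3)[C@H]2C(=O)O)ccc1OS(=O)(=O)c1ccc(C)cc1
F9 | step 11 | bis[(4R,4aS,6R,7S,7aR)-2,4,7-trimethyloctahydro-1H-cyclopenta[c]pyridin-6-yl] (1α,2α,3β,4β)-2,4-bis{3-methoxy-4-[(4-methylbenzenesulfonyl)oxy]phenyl}cyclobutane-1,3-dicarboxylate | COc1cc([C@H]2[C@H](C(=O)O[C@@H]3C[C@@H]4[C@@H](CN(C)C[C@@H]4C)[C@@H]3C)[C@H](c3ccc(OS(=O)(=O)c4ccc(C)cc4)c(OC)c3)[C@H]2C(=O)O[C@@H]2C[C@@H]3[C@@H](CN(C)C[C@@H]3C)[C@@H]2C)ccc1OS(=O)(=O)c1ccc(C)cc1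
F10 | step 12 | (4R,4aS,6R,7S,7aR)-2,4,7-trimethyloctahydro-1H-cyclopenta[c]pyridin-6-yl 4-nitrobenzoate | O=C(O[C@@H]1C[C@@H]2[C@@H](CN(C)C[C@@H]2C)[C@@H]1C)c1ccc([N+](=O)[O-])cc1
F11 | step 12 | (4R,4aS,6R,7S,7aR)-2,4,7-trimethyloctahydro-1H-cyclopenta[c]pyridin-6-ol | O[C@@H]1C[C@@H]2[C@@H](CN(C)C[C@@H]2C)[C@@H]1C
F12 | step 12 | (1α,2α,3β,4β)-2,4-bis[4-(benzyloxy)-3-methoxyphenyl]cyclobutane-1,3-dicarbonyl dichloride | COc1cc([C@H]2[C@H](C(=O)Cl)[C@H](c3ccc(OCc4ccccc4)c(OC)c3)[C@H]2C(=O)Cl)ccc1OCc1ccccc1
A1 | alternative 1 | dimethyl (1α,2α,3β,4β)-2,4-bis(4-acetoxy-3-methoxyphenyl)cyclobutane-1,3-dicarboxylate | COc1cc([C@H]2[C@H](C(=O)OC)[C@H](c3ccc(OC(C)=O)c(OC)c3)[C@H]2C(=O)OC)ccc1OC(C)=O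
A2 | alternative 1 | dimethyl 3,5-bis(4-acetoxy-3-methoxyphenyl)pyrrolidine-2,4-dicarboxylate (racemic; 2,3-cis, 3,4-trans, 4,5-cis, one enantiomer drawn) | COc1cc([C@H]2N[C@H](C(=O)OC)[C@H](c3ccc(OC(C)=O)c(OC)c3)[C@H]2C(=O)OC)ccc1OC(C)=O
A3 | alternative 2 | (4R,4aS,7S,7aR)-2,4,7-trimethyloctahydro-6H-cyclopenta[c]pyridin-6-one | O=C1C[C@@H]2[C@@H](CN(C)C[C@@H]2C)[C@@H]1C
A4 | alternative 2 | 1,3-dioxoisoindolin-2-yl N-methyl-N-{(2R)-2-[(1R)-3-methyl-4-oxocyclopent-2-en-1-yl]propyl}glycinate | O=C1C[C@@H]([C@@H](C)CN(C)CC(=O)ON2C(=O)c3ccccc3C2=O)C=C1C
A5 | alternative 3 | anti head-to-tail photodimer of 7-(benzyloxy)-6-methoxycoumarin (centrosymmetric bis-dihydrocoumarin) | COc1cc3[C@H]2[C@H](C(=O)Oc4cc(OCc5ccccc5)c(OC)cc46)[C@H]6[C@H]2C(=O)Oc3cc1OCc1ccccc1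
A6 | alternative 3 | 7-(benzyloxy)-6-methoxy-2H-chromen-2-one | COc1cc2ccc(=O)oc2cc1OCc1ccccc1
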